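**Plan**

1. Cuts: (a) the C2–C3 single bond of the heptatrienyl chain (Mizoroki–Heck; vinyl carbinol plus bromodienamide 27); (b) the ring C–N bond of the enamide (2-bromoenone 10 plus trienamide 17); (c) the epoxycyclohexenone ring itself, from which the N-bearing sp2 carbon is excised between the ketone carbon and the vinylic CH, leaving a 2,3-epoxy-4-hydroxy-4-vinylcyclopentanone.
2. Enabling feature: in the six-membered carbocycle the carbon that carries nitrogen lies between the C=O carbon and the ring =CH (a C(=O)–C(X)=CH triad). This is what dihalocarbene ring enlargement of a cyclopentanone silyl enol ether delivers. The other alpha carbon is an epoxide carbon and cannot enolise, so the enol ether forms on one side only.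
3. Forward order: chiral-pool cyclopentene ring, then the fused epoxide ring, then a transient cyclopropane, then the six-membered ring by one-carbon enlargement, then C–N coupling of the upper chain, then Heck attachment of the lower chain.
4. Stereochemistry: all three ring stereocentres derive from the one stereocentre of (R)-4-silyloxycyclopentenone by substrate control (vinyl adds anti to the silyloxy group; both cis hydroxyls deliver the peracid), after which that relay centre is oxidised to the ketone. The side-chain centre comes from (R)-2-methylbutan-1-ol; the E alkenes come from the Wittig, Horner–Wadsworth–Emmons and Heck steps.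

Key step: step 6

Assumption: (R)-2-methylbutan-1-ol and (R)-4-[(tert-butyldimethylsilyl)oxy]cyclopent-2-en-1-one are bought as single enantiomers; the aldehyde from the former is trapped in the flask to avoid enolisation.

**Route**

Step 1
Reactants: 1 (R)-4-[(tert-butyldimethylsilyl)oxy]cyclopent-2-en-1-one; 2 vinylmagnesium bromide
Product: 3 (1R,4R)-4-[(tert-butyldimethylsilyl)oxy]-1-ethenylcyclopent-2-en-1-ol
Conditions: CeCl3 (anhydrous), THF, −78 °C; aq. NH4Cl
Reagents that add atoms: none
Why: Organocerium-mediated Grignard 1,2-addition to the enone should place the vinyl group anti to the silyloxy substituent, so the new tertiary hydroxyl is cis to the silyloxy group.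

Step 2
Reactants: 3 (1R,4R)-4-[(tert-butyldimethylsilyl)oxy]-1-ethenylcyclopent-2-en-1-ol
Product: 4 (1R,3R)-1-ethenylcyclopent-4-ene-1,3-diol
Conditions: TBAF, THF, 0 °C to rt
Reagents that add atoms: none
Why: Fluoride desilylation frees the secondary hydroxyl without touching the tertiary bis-allylic alcohol, giving the cis-diol.

Step 3
Reactants: 4 (1R,3R)-1-ethenylcyclopent-4-ene-1,3-diol
Product: 5 (1R,2R,4R,5R)-2-ethenyl-6-oxabicyclo[3.1.0]hexane-2,4-diol
Conditions: mCPBA (1.1 equiv), CH2Cl2, 0 °C
Reagents that add atoms: 3-chloroperbenzoic acid, OOC(=O)c1cccc(Cl)c1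
Why: Henbest hydroxyl-directed epoxidation: both cis allylic hydroxyls should deliver the peracid to the same face of the ring alkene (epoxide cis to both OH), and the monosubstituted vinyl group should react far more slowly.

Step 4
Reactants: 5 (1R,2R,4R,5R)-2-ethenyl-6-oxabicyclo[3.1.0]hexane-2,4-diol
Product: 6 (1S,4R,5R)-4-ethenyl-4-hydroxy-6-oxabicyclo[3.1.0]hexan-2-one
Conditions: Dess–Martin periodinane, NaHCO3, CH2Cl2, 0 °C to rt
Reagents that add atoms: none
Why: Dess–Martin oxidation converts only the secondary alcohol to the ketone; this removes the relay stereocentre and leaves the carbinol and epoxide centres unchanged.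

Step 5
Reactants: 6 (1S,4R,5R)-4-ethenyl-4-hydroxy-6-oxabicyclo[3.1.0]hexan-2-one
Product: 7 (1S,4S,5R)-4-ethenyl-2,4-bis[(trimethylsilyl)oxy]-6-oxabicyclo[3.1.0]hex-2-ene
Conditions: TMSOTf (2.5 equiv), Et3N, CH2Cl2, −78 to 0 °C
Reagents that add atoms: trimethylsilyl trifluoromethanesulfonate, C[Si](C)(C)OS(=O)(=O)C(F)(F)F
Why: Soft enolisation can occur only towards the CH2 group because the other alpha carbon is an epoxide carbon, and the tertiary alcohol is silylated at the same time as a temporary protecting group.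

Step 6
Reactants: 7 (1S,4S,5R)-4-ethenyl-2,4-bis[(trimethylsilyl)oxy]-6-oxabicyclo[3.1.0]hex-2-ene; 8 bromoform
Product: 10 (1S,5S,6R)-3-bromo-5-ethenyl-5-[(trimethylsilyl)oxy]-7-oxabicyclo[4.1.0]hept-3-en-2-one, via dibromocyclopropane adduct 9 (not isolated)
Conditions: KOtBu (2.2 equiv), pentane, −30 °C to rt
Reagents that add atoms: none
Why: Deprotonation of bromoform gives dibromocarbene, which adds in a concerted [2+1] cheletropic fashion to the electron-rich silyl enol ether (closing the three-membered ring of 9); the 1-siloxy-6,6-dibromobicyclo[3.1.0]hexane unit then undergoes the thermally allowed disrotatory two-electron electrocyclic opening, in which the bromide syn to the five-membered ring leaves while the bond shared by the three- and five-membered rings breaks, so the carbene carbon is inserted between the former carbonyl carbon and the former CH2 and the ring grows from five to six atoms. The resulting 2-bromoallyl cation is an oxocarbenium ion at its siloxy terminus and should collapse by transfer of the silyl group to tert-butoxide, giving the 2-bromocyclohex-2-enone directly. The closest known reaction type is the one-carbon ring enlargement of cyclic silyl enol ethers to 2-halocycloalk-2-enones with dihalocarbenes. The six-membered ring arises by cleavage of the internal cyclopropane bond, not by a cyclisation, and the only ring that is closed, the transient cyclopropane, closes by carbene cycloaddition; its two new stereocentres are erased on opening, so no new stereocentre remains and the carbinol and the two epoxide centres, which take no part, are carried over unchanged. The step needs chemoselectivity for the enol ether over the monosubstituted vinyl group (secured by the much higher nucleophilicity of the siloxy alkene and by limiting the bromoform), a single regiochemistry of opening (only the siloxy-stabilised allyl cation can form), and survival of the epoxide (excess tert-butoxide traps the silyl group before a silyl bromide can open it).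

Step 7
Reactants: 11 (R)-2-methylbutan-1-ol; 12 (triphenylphosphoranylidene)acetaldehyde
Product: 14 (2E,4R)-4-methylhex-2-enal, via (R)-2-methylbutanal 13 (not isolated)
Conditions: TEMPO (cat.), PhI(OAc)2, CH2Cl2, rt; then 12, rt to 40 °C
Reagents that add atoms: none
Why: Nitroxyl-catalysed oxidation followed in the same flask by Wittig reaction with the stabilised formyl ylide should give the E enal without isolating the volatile, enolisable aldehyde.

Step 8
Reactants: 14 (2E,4R)-4-methylhex-2-enal; 15 triethyl 4-phosphonocrotonate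
Product: 16 ethyl (2E,4E,6E,8R)-8-methyldeca-2,4,6-trienoate
Conditions: LiHMDS, THF, −78 to 0 °C
Reagents that add atoms: none
Why: Vinylogous Horner–Wadsworth–Emmons olefination should form the new C4=C5 bond E and keep the E geometry of both partners.

Step 9
Reactants: 16 ethyl (2E,4E,6E,8R)-8-methyldeca-2,4,6-trienoate
Product: 17 (2E,4E,6E,8R)-8-methyldeca-2,4,6-trienamide
Conditions: AlMe3, NH4Cl, toluene, 0 to 50 °C; aq. HCl work-up
Reagents that add atoms: ammonium chloride, [NH4+].[Cl-]
Why: Aminolysis of the ester by the aluminium amide made from AlMe3 and NH4Cl (Weinreb-type amidation) attacks the ester carbonyl directly and should leave the triene and the remote stereocentre untouched.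

Step 10
Reactants: 10 (1S,5S,6R)-3-bromo-5-ethenyl-5-[(trimethylsilyl)oxy]-7-oxabicyclo[4.1.0]hept-3-en-2-one; 17 (2E,4E,6E,8R)-8-methyldeca-2,4,6-trienamide
Product: 19 (2E,4E,6E,8R)-N-[(1S,5S,6R)-5-ethenyl-5-hydroxy-2-oxo-7-oxabicyclo[4.1.0]hept-3-en-3-yl]-8-methyldeca-2,4,6-trienamide, via trimethylsilyl ether 18 (not isolated)
Conditions: CuI (copper monoiodide, 20 mol %), 3,4,7,8-tetramethyl-1,10-phenanthroline (40 mol %), Cs2CO3, DMA, 50 °C; then citric acid, MeOH, 0 °C
Reagents that add atoms: none
Why: Goldberg-type copper-catalysed N-alkenylation of the primary amide with the activated, non-enolisable 2-bromoenone should install the enamide at the brominated carbon, and mild acidic methanolysis then removes the tertiary trimethylsilyl ether.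

Step 11
Reactants: 20 glutaconaldehyde potassium salt
Product: 21 (2E,4E)-5-bromopenta-2,4-dienal
Conditions: PPh3, Br2, CH2Cl2, 0 °C to rt; then cat. I2 to equilibrate to the E,E isomer
Reagents that add atoms: bromine, BrBr
Why: Dibromotriphenylphosphorane turns the enolate oxygen into an oxyphosphonium leaving group that bromide displaces by addition–elimination (Appel-type deoxybromination of a vinylogous formate).

Step 12
Reactants: 21 (2E,4E)-5-bromopenta-2,4-dienal
Product: 22 (2E,4E)-5-bromopenta-2,4-dienoic acid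
Conditions: NaClO2, NaH2PO4, 2-methylbut-2-ene, t-BuOH/H2O, 0 °C to rt
Reagents that add atoms: sodium chlorite, [Na+].[O-]Cl=O
Why: Pinnick oxidation converts the dienal to the acid without affecting the bromodiene, the alkene scavenger removing hypochlorous acid.

Step 13
Reactants: 23 cyclopentane-1,3-dione
Product: 24 2-(hydroxyimino)cyclopentane-1,3-dione
Conditions: NaNO2, aq. HCl, 0 °C
Reagents that add atoms: sodium nitrite, [Na+].[O-]N=O
Why: Electrophilic nitrosation at the doubly activated C2 of the enolised 1,3-dione gives the nitroso compound, which tautomerises to the oxime.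

Step 14
Reactants: 24 2-(hydroxyimino)cyclopentane-1,3-dione
Product: 25 2-amino-3-hydroxycyclopent-2-en-1-one hydrochloride
Conditions: H2 (1 atm), Pd/C, HCl, EtOH, rt
Reagents that add atoms: hydrogen chloride, Cl
Why: Catalytic hydrogenation of the oxime gives the primary amine, trapped as its hydrochloride to prevent self-condensation.

Step 15
Reactants: 22 (2E,4E)-5-bromopenta-2,4-dienoic acid; 25 2-amino-3-hydroxycyclopent-2-en-1-one hydrochloride
Product: 27 (2E,4E)-5-bromo-N-(2-hydroxy-5-oxocyclopent-1-en-1-yl)penta-2,4-dienamide, via (2E,4E)-5-bromopenta-2,4-dienoyl chloride 26 (not isolated)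
Conditions: (COCl)2, cat. DMF, CH2Cl2, 0 °C to rt, evaporate; then 25, Et3N, CH2Cl2/DMF, 0 °C to rt
Reagents that add atoms: none
Why: Acid chloride formation and N-acylation of the liberated amino-dione; any O-acylated enol ester should transfer its acyl group to nitrogen to give the stable enol amide.

Step 16
Reactants: 19 (2E,4E,6E,8R)-N-[(1S,5S,6R)-5-ethenyl-5-hydroxy-2-oxo-7-oxabicyclo[4.1.0]hept-3-en-3-yl]-8-methyldeca-2,4,6-trienamide; 27 (2E,4E)-5-bromo-N-(2-hydroxy-5-oxocyclopent-1-en-1-yl)penta-2,4-dienamide
Product: 28 (2E,4E,6E,8R)-N-[(1S,5S,6R)-5-hydroxy-5-[(1E,3E,5E)-7-[(2-hydroxy-5-oxocyclopent-1-en-1-yl)amino]-7-oxohepta-1,3,5-trien-1-yl]-2-oxo-7-oxabicyclo[4.1.0]hept-3-en-3-yl]-8-methyldeca-2,4,6-trienamide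
Conditions: Pd(OAc)2 (10 mol %), n-Bu4NCl, NaHCO3, DMF, 45 °C, dark, argon
Reagents that add atoms: none
Why: Mizoroki–Heck reaction: the dienylpalladium bromide formed from 27 and zerovalent palladium should add to the only monosubstituted alkene of 19 at its terminal carbon, and syn beta-hydride elimination, possible only away from the quaternary carbinol carbon, gives the E alkene with the E,E geometry of 27 retained.

**Compound list**

1 | (R)-4-[(tert-butyldimethylsilyl)oxy]cyclopent-2-en-1-one | O=C1C=C[C@H](O[Si](C)(C)C(C)(C)C)C1 | starting material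
2 | vinylmagnesium bromide | C=C[Mg]Br | starting material
3 | (1R,4R)-4-[(tert-butyldimethylsilyl)oxy]-1-ethenylcyclopent-2-en-1-ol | C=C[C@@]1(O)C=C[C@H](O[Si](C)(C)C(C)(C)C)C1 | intermediate
4 | (1R,3R)-1-ethenylcyclopent-4-ene-1,3-diol | C=C[C@@]1(O)C=C[C@H](O)C1 | intermediate
5 | (1R,2R,4R,5R)-2-ethenyl-6-oxabicyclo[3.1.0]hexane-2,4-diol (epoxide cis to both hydroxyls) | C=C[C@@]1(O)[C@@H]2O[C@@H]2[C@H](O)C1 | intermediate
6 | (1S,4R,5R)-4-ethenyl-4-hydroxy-6-oxabicyclo[3.1.0]hexan-2-one | C=C[C@@]1(O)[C@@H]2O[C@@H]2C(=O)C1 | intermediate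
7 | (1S,4S,5R)-4-ethenyl-2,4-bis[(trimethylsilyl)oxy]-6-oxabicyclo[3.1.0]hex-2-ene | C=C[C@@]1(O[Si](C)(C)C)[C@@H]2O[C@@H]2C(O[Si](C)(C)C)=C1 | intermediate
8 | bromoform | BrC(Br)Br | starting material
9 | 7,7-dibromo-5-ethenyl-1,5-bis[(trimethylsilyl)oxy]-3-oxatricyclo[4.1.0.0(2,4)]heptane, cyclopropane drawn anti to the epoxide (not isolated) | C=C[C@@]1(O[Si](C)(C)C)[C@@H]2O[C@@H]2[C@]3(O[Si](C)(C)C)[C@H]1C3(Br)Br | intermediate
10 | (1S,5S,6R)-3-bromo-5-ethenyl-5-[(trimethylsilyl)oxy]-7-oxabicyclo[4.1.0]hept-3-en-2-one | BrC1=C[C@@](O[Si](C)(C)C)(C=C)[C@@H]2O[C@@H]2C1=O | intermediate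
11 | (R)-2-methylbutan-1-ol | CC[C@@H](C)CO | starting material
12 | (triphenylphosphoranylidene)acetaldehyde | O=CC=P(c1ccccc1)(c1ccccc1)c1ccccc1 | starting material
13 | (R)-2-methylbutanal (not isolated) | CC[C@@H](C)C=O | intermediate
14 | (2E,4R)-4-methylhex-2-enal | CC[C@@H](C)/C=C/C=O | intermediate
15 | triethyl 4-phosphonocrotonate | CCOC(=O)/C=C/CP(=O)(OCC)OCC | starting material
16 | ethyl (2E,4E,6E,8R)-8-methyldeca-2,4,6-trienoate | CC[C@@H](C)/C=C/C=C/C=C/C(=O)OCC | intermediate
17 | (2E,4E,6E,8R)-8-methyldeca-2,4,6-trienamide | CC[C@@H](C)/C=C/C=C/C=C/C(N)=O | intermediate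
18 | (2E,4E,6E,8R)-N-[(1S,5S,6R)-5-ethenyl-2-oxo-5-[(trimethylsilyl)oxy]-7-oxabicyclo[4.1.0]hept-3-en-3-yl]-8-methyldeca-2,4,6-trienamide (not isolated) | CC[C@@H](C)/C=C/C=C/C=C/C(=O)NC1=C[C@@](O[Si](C)(C)C)(C=C)[C@@H]2O[C@@H]2C1=O | intermediate
19 | (2E,4E,6E,8R)-N-[(1S,5S,6R)-5-ethenyl-5-hydroxy-2-oxo-7-oxabicyclo[4.1.0]hept-3-en-3-yl]-8-methyldeca-2,4,6-trienamide | CC[C@@H](C)/C=C/C=C/C=C/C(=O)NC1=C[C@@](O)(C=C)[C@@H]2O[C@@H]2C1=O | intermediate
20 | glutaconaldehyde potassium salt | [K+].[O-]/C=C/C=C/C=O | starting material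
21 | (2E,4E)-5-bromopenta-2,4-dienal | Br/C=C/C=C/C=O | intermediate
22 | (2E,4E)-5-bromopenta-2,4-dienoic acid | Br/C=C/C=C/C(=O)O | intermediate
23 | cyclopentane-1,3-dione | O=C1CCC(=O)C1 | starting material
24 | 2-(hydroxyimino)cyclopentane-1,3-dione | ON=C1C(=O)CCC1=O | intermediate
25 | 2-amino-3-hydroxycyclopent-2-en-1-one hydrochloride | Cl.NC1=C(O)CCC1=O | intermediate
26 | (2E,4E)-5-bromopenta-2,4-dienoyl chloride (not isolated) | Br/C=C/C=C/C(Cl)=O | intermediate
27 | (2E,4E)-5-bromo-N-(2-hydroxy-5-oxocyclopent-1-en-1-yl)penta-2,4-dienamide | Br/C=C/C=C/C(=O)NC1=C(O)CCC1=O | intermediate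
28 | (2E,4E,6E,8R)-N-[(1S,5S,6R)-5-hydroxy-5-[(1E,3E,5E)-7-[(2-hydroxy-5-oxocyclopent-1-en-1-yl)amino]-7-oxohepta-1,3,5-trien-1-yl]-2-oxo-7-oxabicyclo[4.1.0]hept-3-en-3-yl]-8-methyldeca-2,4,6-trienamide | CC[C@@H](C)/C=C/C=C/C=C/C(=O)NC1=C[C@@](O)(/C=C/C=C/C=C/C(=O)NC2=C(O)CCC2=O)[C@@H]2O[C@@H]2C1=O | target

**Summary**

Total steps: 16. Longest linear sequence: 8 steps (steps 1 to 6, 10 and 16).

Steps most likely to fail:

Step 6. The carbene may also add to the vinyl group, the epoxide may be opened by a silyl halide or by alkoxide, or the bromoenone may degrade in the basic medium as it forms. The fallback sets out from 7 and keeps the one-carbon enlargement but makes it oxidative. Simmons–Smith cyclopropanation of the enol ether (Et2Zn, CH2I2, CH2Cl2, 0 °C) should give the siloxycyclopropane F1. Oxidative opening with FeCl3 in DMF at 0 °C should give the ring-enlarged 3-chloro ketone F2, and NaOAc in MeOH the enone F3. Alpha-iodination with I2 and pyridine in CH2Cl2 should give the 2-iodoenone F4, which takes the place of 10 in step 10 and rejoins the route at 19.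

Step 10. Coupling at the hindered alkenyl bromide may be slow, and the amidate or the base may attack the enone by conjugate addition or degrade the epoxy ketone. The fallback sets out from 10 and separates C–N bond formation from amide formation. Buchwald–Hartwig amination with benzophenone imine (Pd2(dba)3, Xantphos, Cs2CO3, dioxane, 60 °C) should give the N-diphenylmethylidene aminoenone F5, and aqueous citric acid in THF should release the free 2-aminoenone F6 with loss of the silyl ether. In parallel, LiOH hydrolysis of 16 gives the trienoic acid F7, and oxalyl chloride with cat. DMF gives the trienoyl chloride F8. N-Acylation of F6 with F8 (pyridine, CH2Cl2, 0 °C) comes back to the route at 19.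

Step 16. Insertion next to the quaternary carbinol centre may be slow, palladium hydride species may isomerise the polyene double bonds, and the product may decompose on prolonged warming with base. The fallback sets out from 19. Cross-metathesis with vinylboronic acid pinacol ester (second-generation Hoveyda–Grubbs catalyst, CH2Cl2, 40 °C) should give the (E)-alkenyl pinacol boronate F9. Suzuki–Miyaura coupling of F9 with 27 (Pd(dppf)Cl2, K3PO4, THF/H2O, rt) comes back to the route at 28.

Further compounds
F1 | step 6 | 5-ethenyl-1,5-bis[(trimethylsilyl)oxy]-3-oxatricyclo[4.1.0.0(2,4)]heptane | C=C[C@@]1(O[Si](C)(C)C)[C@@H]2O[C@@H]2[C@]3(O[Si](C)(C)C)[C@H]1C3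
F2 | step 6 | 4-chloro-5-ethenyl-5-[(trimethylsilyl)oxy]-7-oxabicyclo[4.1.0]heptan-2-one (mixture at the chlorine-bearing carbon) | C1C(Cl)[C@@](O[Si](C)(C)C)(C=C)[C@@H]2O[C@@H]2C1=O
F3 | step 6 | (1S,5S,6R)-5-ethenyl-5-[(trimethylsilyl)oxy]-7-oxabicyclo[4.1.0]hept-3-en-2-one | C1=C[C@@](O[Si](C)(C)C)(C=C)[C@@H]2O[C@@H]2C1=O
F4 | step 6 | (1S,5S,6R)-5-ethenyl-3-iodo-5-[(trimethylsilyl)oxy]-7-oxabicyclo[4.1.0]hept-3-en-2-one | IC1=C[C@@](O[Si](C)(C)C)(C=C)[C@@H]2O[C@@H]2C1=O
F5 | step 10 | (1S,5S,6R)-3-[(diphenylmethylidene)amino]-5-ethenyl-5-[(trimethylsilyl)oxy]-7-oxabicyclo[4.1.0]hept-3-en-2-one | C(c1ccccc1)(c1ccccc1)=NC1=C[C@@](O[Si](C)(C)C)(C=C)[C@@H]2O[C@@H]2C1=O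
F6 | step 10 | (1S,5S,6R)-3-amino-5-ethenyl-5-hydroxy-7-oxabicyclo[4.1.0]hept-3-en-2-one | NC1=C[C@@](O)(C=C)[C@@H]2O[C@@H]2C1=O
F7 | step 10 | (2E,4E,6E,8R)-8-methyldeca-2,4,6-trienoic acid | CC[C@@H](C)/C=C/C=C/C=C/C(=O)O
F8 | step 10 | (2E,4E,6E,8R)-8-methyldeca-2,4,6-trienoyl chloride | CC[C@@H](C)/C=C/C=C/C=C/C(Cl)=O
F9 | step 16 | (2E,4E,6E,8R)-N-[(1S,5S,6R)-5-hydroxy-2-oxo-5-[(E)-2-(4,4,5,5-tetramethyl-1,3,2-dioxaborolan-2-yl)ethenyl]-7-oxabicyclo[4.1.0]hept-3-en-3-yl]-8-methyldeca-2,4,6-trienamide | CC[C@@H](C)/C=C/C=C/C=C/C(=O)NC1=C[C@@](O)(/C=C/B2OC(C)(C)C(C)(C)O2)[C@@H]2O[C@@H]2C1=O
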